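**Retrosynthetic overview**

1. The target ⇐ MOM removal and mono-O-methylation of a C2-symmetric 1,1′-diol (the two benzylic OH groups are homotopic); each C3–Cl ⇐ C3–OH by Appel inversion.
2. Both benzylic C1–O bonds and both C3 carbinols ⇐ one enantioselective hydrative oxa-Michael/Tishchenko cascade on a C2-symmetric [7.7]paracyclophane bis-enone (key C–O bond formation, four stereocentres).
3. The 22-membered ring (the only ring formed; both arenes are bought) ⇐ head-to-tail double Horner–Wadsworth–Emmons macrodimerisation of one aryl-aldehyde/β-ketophosphonate monomer.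
4. Monomer ⇐ γ-alkylation of dimethyl (2-oxopropyl)phosphonate dianion with a primary iodide; its C7 stereocentre ⇐ Cu-catalysed asymmetric allylic butylation of a cinnamyl chloride made from MOM-protected 3,5-dihydroxybenzaldehyde acetal by ortho-lithiation/acrolein addition.

Assumption: for the catalyst-controlled epoxidation on a new substrate (in the fallback to step 8) the catalyst antipode named is the one expected by analogy to give the drawn configuration; the mirror-image catalyst is equally available and is used if the sense proves opposite. For steps 4 and 8, also catalyst-controlled on new substrates, both antipodes are available and the one that gives the drawn configuration is chosen by trial.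

Locants used for the macrocycles (18–24, F6, F7): each seven-carbon bridge is numbered from C1 (benzylic carbon on the arene carbon para to the butyl-bearing bridge end; O-bearing in the target) through C3 (Cl-bearing) to C7 (benzylic, butyl-bearing, bound to the arene carbon flanked by the two oxygens). Primes mark the second bridge. The target is (1S,3S,7R,1′S,3′S,7′R) with 1-OMe and 1′-OH.

**Route**

Step 1
Reactants: 1 3,5-dihydroxybenzaldehyde
Product: 2 3,5-bis(methoxymethoxy)benzaldehyde
Conditions: MOMCl (2.6 equiv), i-Pr2NEt (3 equiv), CH2Cl2, 0 °C to rt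
Reagents that add atoms: chloromethyl methyl ether COCCl
Why: Base-mediated O-alkylation (MOM protection) of both phenols leaves the aldehyde untouched and installs the groups that later direct ortho-lithiation.

Step 2
Reactants: 2 3,5-bis(methoxymethoxy)benzaldehyde
Product: 3 1-(dimethoxymethyl)-3,5-bis(methoxymethoxy)benzene
Conditions: HC(OMe)3 (3 equiv), MeOH, PPTS (5 mol %), rt; Et3N quench
Reagents that add atoms: trimethyl orthoformate COC(OC)OC
Why: Acid-catalysed acetalisation with the orthoformate as water scavenger masks the aldehyde against RLi/RMgX, and PPTS at rt is too weak to cleave aryl MOM ethers.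

Step 3
Reactants: 3 1-(dimethoxymethyl)-3,5-bis(methoxymethoxy)benzene; 4 acrolein
Product: 8 2-[(E)-3-chloroprop-1-en-1-yl]-5-(dimethoxymethyl)-1,3-bis(methoxymethoxy)benzene, via aryllithium 5 (not isolated), via lithium allylic alkoxide 6 (not isolated), via allylic mesylate 7 (not isolated)
Conditions: n-BuLi (1.1 equiv), THF, 0 °C, 1 h; acrolein, −78 °C; MsCl (1.2 equiv), −78 to 0 °C; filtered through basic alumina and used crude
Reagents that add atoms: methanesulfonyl chloride CS(=O)(=O)Cl
Why: Directed ortho-metalation at the position flanked by both OMOM groups, 1,2-addition to acrolein, O-mesylation of the lithium alkoxide and chloride return with allylic transposition (ion pair/SN2′) give the conjugated, less hindered (E)-cinnamyl chloride; no stereocentre is carried on.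

Step 4
Reactants: 8 2-[(E)-3-chloroprop-1-en-1-yl]-5-(dimethoxymethyl)-1,3-bis(methoxymethoxy)benzene; 9 n-butylmagnesium bromide
Product: 10 5-(dimethoxymethyl)-2-[(3R)-hept-1-en-3-yl]-1,3-bis(methoxymethoxy)benzene
Conditions: n-BuMgBr (1.3 equiv, slow addition), CuTC (3 mol %), L* (3.3 mol %; 2,2′-biphenol phosphoramidite of C2-symmetric bis[1-(2-methoxyphenyl)ethyl]amine, the ligand antipode that gives 3R), CH2Cl2, −78 °C
Reagents that add atoms: none
Why: Copper-catalysed asymmetric allylic alkylation (γ-selective SN2′) in which the chiral phosphoramidite–Cu complex delivers butyl to one face of the E-alkene, setting the butyl-bearing benzylic stereocentre as R.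

Step 5
Reactants: 10 5-(dimethoxymethyl)-2-[(3R)-hept-1-en-3-yl]-1,3-bis(methoxymethoxy)benzene
Product: 12 5-(dimethoxymethyl)-2-[(3R)-1-iodoheptan-3-yl]-1,3-bis(methoxymethoxy)benzene, via alkylzirconocene chloride 11 (not isolated)
Conditions: Cp2Zr(H)Cl (1.5 equiv), THF, rt, 2 h; I2 (1.5 equiv), 0 °C
Reagents that add atoms: iodine II
Why: Hydrozirconation puts Zr on the terminal carbon (anti-Markovnikov) and iodinolysis of the C–Zr bond gives the primary iodide without touching the adjacent stereocentre, and I2 without base or activator does not iodinate the arene at 0 °C.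

Step 6
Reactants: 12 5-(dimethoxymethyl)-2-[(3R)-1-iodoheptan-3-yl]-1,3-bis(methoxymethoxy)benzene; 13 dimethyl (2-oxopropyl)phosphonate
Product: 16 dimethyl {(6R)-6-[4-formyl-2,6-bis(methoxymethoxy)phenyl]-2-oxodecyl}phosphonate, via phosphonate dianion 14 (not isolated), via acetal ketophosphonate 15 (not isolated)
Conditions: 13 (3 equiv), NaH, THF, 0 °C; n-BuLi, 0 °C; then 12, 0 °C to rt; work-up 1 M aq HCl/THF, rt, 30 min
Reagents that add atoms: water O
Why: γ-Alkylation of the β-ketophosphonate dianion (the more basic terminal carbanion attacks the primary iodide, SN2) builds the chain, and the dilute-acid work-up hydrolyses the aryl dimethyl acetal while aryl MOM ethers survive.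

Step 7
Reactants: 16 dimethyl {(6R)-6-[4-formyl-2,6-bis(methoxymethoxy)phenyl]-2-oxodecyl}phosphonate (two molecules, head-to-tail)
Product: 18 (1E,1′E,7R,7′R)-tetra-O-MOM [7.7]paracyclophane-1,1′-diene-3,3′-dione (bis-enone), via linear seco-dimer 17 (not isolated)
Conditions: LiCl (10 equiv), DBU (4 equiv), MeCN/THF, 0.01 M, rt, 24 h
Reagents that add atoms: none
Why: Two Masamune–Roush Horner–Wadsworth–Emmons olefinations, first intermolecular head-to-tail and then ring-closing to the 22-membered ring, give both enones E; one monomer cannot close on itself because an 11-membered E-enone paracyclophane is too strained.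

Step 8
Reactants: 18 (1E,1′E,7R,7′R)-tetra-O-MOM [7.7]paracyclophane-1,1′-diene-3,3′-dione
Product: 20 (1S,3R,7R,1′S,3′R,7′R)-tetra-O-MOM 3,3′-dihydroxy-[7.7]paracyclophane-1,1′-diyl bis(2,2-dimethylpropanoate), via bis-hemiacetal adduct 19 (not isolated)
Conditions: LLB·LiOH [LaLi3(binaphthoxide)3/LiOH 1:1, 20 mol % per enone; of the handedness that gives 1S,1′S], t-BuCHO (12 equiv), H2O (2.4 equiv), THF, −20 °C, 48–72 h
Reagents that add atoms: pivalaldehyde CC(C)(C)C=O; water O
Why: Proposed new method: a hydrative oxa-Michael/Evans–Tishchenko cascade in which the La–OH/Li–OH site adds to t-BuCHO to give a metal-bound gem-diolate that adds reversibly to the β-carbon of the La-activated enone (C–O bond formation), the resulting β-(hemiacetal-oxy) ketone, which is exactly the intermediate of an Evans–Tishchenko reduction, then passes its hemiacetal hydride to the ketone through a La-bridged chair and irreversibly gives the 1,3-anti diol mono-pivalate with the ester on the benzylic oxygen, so that the chiral binaphthoxide pocket selects the (1S) epimer in the hydride-transfer step under dynamic kinetic control (the oxa-Michael step being reversible) and the chair fixes C3 as R; the closest known reaction types are the Evans–Tishchenko reduction of β-hydroxy ketones, LLB-catalysed asymmetric aldol–Tishchenko reactions (reversible aldol, selective Tishchenko step) and oxa-Michael additions of hemiacetal alkoxides.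

Step 9
Reactants: 20 (1S,3R,7R,1′S,3′R,7′R)-tetra-O-MOM 3,3′-dihydroxy-[7.7]paracyclophane-1,1′-diyl bis(2,2-dimethylpropanoate)
Product: 21 (1S,3S,7R,1′S,3′S,7′R)-tetra-O-MOM 3,3′-dichloro-[7.7]paracyclophane-1,1′-diyl bis(2,2-dimethylpropanoate)
Conditions: PPh3 (6 equiv), CCl4/MeCN (1:3), 2,6-lutidine (2 equiv), 50 °C
Reagents that add atoms: carbon tetrachloride ClC(Cl)(Cl)Cl
Why: Appel chlorination, in which chloride displaces the alkoxyphosphonium ion by SN2 with inversion, turns (3R) into (3S) and gives the 1,3-syn Cl/O relationship under neutral aprotic conditions that spare MOM and pivalate groups and contain no electrophilic chlorine for the arene.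

Step 10
Reactants: 21 (1S,3S,7R,1′S,3′S,7′R)-tetra-O-MOM 3,3′-dichloro-[7.7]paracyclophane-1,1′-diyl bis(2,2-dimethylpropanoate)
Product: 22 (1S,3S,7R,1′S,3′S,7′R)-tetra-O-MOM 3,3′-dichloro-[7.7]paracyclophane-1,1′-diol
Conditions: DIBAL-H (6 equiv), CH2Cl2, −78 °C; Rochelle salt work-up
Reagents that add atoms: none
Why: Reductive ester cleavage at −78 °C removes both pivalates at the acyl carbon, so the C1–O bonds and their configuration are retained, and secondary alkyl chlorides and MOM ethers are inert.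

Step 11
Reactants: 22 (1S,3S,7R,1′S,3′S,7′R)-tetra-O-MOM 3,3′-dichloro-[7.7]paracyclophane-1,1′-diol
Product: 23 (1S,3S,7R,1′S,3′S,7′R)-tetra-O-MOM 3,3′-dichloro-1-methoxy-[7.7]paracyclophan-1′-ol
Conditions: Me3OBF4 (1.1 equiv), proton sponge (2 equiv), 4 Å MS, CH2Cl2, 0 °C to rt; chromatographic separation, recovered 22 recycled
Reagents that add atoms: trimethyloxonium tetrafluoroborate C[O+](C)C.F[B-](F)(F)F
Why: O-Methylation with Meerwein salt gives a single mono-ether because the two benzylic OH groups are homotopic (statistical, about 45 % per pass, with diol and bis-ether recovered), and the non-basic conditions avoid alkoxide attack on the γ-chloride.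

Step 12
Reactants: 23 (1S,3S,7R,1′S,3′S,7′R)-tetra-O-MOM 3,3′-dichloro-1-methoxy-[7.7]paracyclophan-1′-ol
Product: 24 target
Conditions: 3 M aq HCl/THF (1:3), 45 °C
Reagents that add atoms: none
Why: Acid hydrolysis of the four aryl MOM acetals frees the resorcinols, while the benzylic C–O bonds do not ionise (the cation is destabilised by two meta oxygens, and the aqueous, methanol-free medium cannot exchange OH for OMe) and secondary chlorides are stable.

**Compound list**

1 | 3,5-dihydroxybenzaldehyde | O=Cc1cc(O)cc(O)c1 | starting material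
2 | 3,5-bis(methoxymethoxy)benzaldehyde | O=Cc1cc(OCOC)cc(OCOC)c1 | intermediate
3 | 1-(dimethoxymethyl)-3,5-bis(methoxymethoxy)benzene | COC(OC)c1cc(OCOC)cc(OCOC)c1 | intermediate
4 | acrolein (prop-2-enal) | C=CC=O | starting material
5 | [4-(dimethoxymethyl)-2,6-bis(methoxymethoxy)phenyl]lithium | [Li]c1c(OCOC)cc(C(OC)OC)cc1OCOC | intermediate (not isolated)
6 | lithium 1-[4-(dimethoxymethyl)-2,6-bis(methoxymethoxy)phenyl]prop-2-en-1-olate (racemic) | [Li]OC(C=C)c1c(OCOC)cc(C(OC)OC)cc1OCOC | intermediate (not isolated)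
7 | 1-[4-(dimethoxymethyl)-2,6-bis(methoxymethoxy)phenyl]prop-2-en-1-yl methanesulfonate (racemic) | CS(=O)(=O)OC(C=C)c1c(OCOC)cc(C(OC)OC)cc1OCOC | intermediate (not isolated)
8 | 2-[(E)-3-chloroprop-1-en-1-yl]-5-(dimethoxymethyl)-1,3-bis(methoxymethoxy)benzene | ClC/C=C/c1c(OCOC)cc(C(OC)OC)cc1OCOC | intermediate
9 | n-butylmagnesium bromide | CCCC[Mg]Br | starting material
10 | 5-(dimethoxymethyl)-2-[(3R)-hept-1-en-3-yl]-1,3-bis(methoxymethoxy)benzene | C=C[C@@H](CCCC)c1c(OCOC)cc(C(OC)OC)cc1OCOC | intermediate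
11 | chlorobis(cyclopentadienyl){(3R)-3-[4-(dimethoxymethyl)-2,6-bis(methoxymethoxy)phenyl]heptyl}zirconium | Cl[Zr](CC[C@@H](CCCC)c1c(OCOC)cc(C(OC)OC)cc1OCOC)(C1C=CC=C1)C1C=CC=C1 | intermediate (not isolated)
12 | 5-(dimethoxymethyl)-2-[(3R)-1-iodoheptan-3-yl]-1,3-bis(methoxymethoxy)benzene | ICC[C@@H](CCCC)c1c(OCOC)cc(C(OC)OC)cc1OCOC | intermediate
13 | dimethyl (2-oxopropyl)phosphonate | CC(=O)CP(=O)(OC)OC | starting material
14 | sodium lithium 1,3-dianion of dimethyl (2-oxopropyl)phosphonate | [Li+].[Na+].[CH2-]C(=O)[CH-]P(=O)(OC)OC | intermediate (not isolated)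
15 | dimethyl {(6R)-6-[4-(dimethoxymethyl)-2,6-bis(methoxymethoxy)phenyl]-2-oxodecyl}phosphonate | COP(=O)(OC)CC(=O)CCC[C@@H](CCCC)c1c(OCOC)cc(C(OC)OC)cc1OCOC | intermediate (not isolated)
16 | dimethyl {(6R)-6-[4-formyl-2,6-bis(methoxymethoxy)phenyl]-2-oxodecyl}phosphonate | COP(=O)(OC)CC(=O)CCC[C@@H](CCCC)c1c(OCOC)cc(C=O)cc1OCOC | intermediate
17 | linear head-to-tail seco-dimer (E-enone with aldehyde and ketophosphonate termini; both butyl-bearing centres R) | COP(=O)(OC)CC(=O)CCC[C@@H](CCCC)c1c(OCOC)cc(/C=C/C(=O)CCC[C@@H](CCCC)c2c(OCOC)cc(C=O)cc2OCOC)cc1OCOC | intermediate (not isolated)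
18 | (1E,1′E,7R,7′R)-tetra-O-MOM [7.7]paracyclophane-1,1′-diene-3,3′-dione | CCCC[C@@H]1CCCC(=O)/C=C/c2cc(OCOC)c(c(OCOC)c2)[C@H](CCCC)CCCC(=O)/C=C/c2cc(OCOC)c1c(OCOC)c2 | intermediate
19 | (1S,7R,1′S,7′R)-tetra-O-MOM 1,1′-bis[(1-hydroxy-2,2-dimethylpropyl)oxy]-[7.7]paracyclophane-3,3′-dione (hemiacetal carbons undefined) | CCCC[C@@H]1CCCC(=O)C[C@H](OC(O)C(C)(C)C)c2cc(OCOC)c(c(OCOC)c2)[C@H](CCCC)CCCC(=O)C[C@H](OC(O)C(C)(C)C)c2cc(OCOC)c1c(OCOC)c2 | intermediate (not isolated)
20 | (1S,3R,7R,1′S,3′R,7′R)-tetra-O-MOM 3,3′-dihydroxy-[7.7]paracyclophane-1,1′-diyl bis(2,2-dimethylpropanoate) | CCCC[C@@H]1CCC[C@@H](O)C[C@H](OC(=O)C(C)(C)C)c2cc(OCOC)c(c(OCOC)c2)[C@H](CCCC)CCC[C@@H](O)C[C@H](OC(=O)C(C)(C)C)c2cc(OCOC)c1c(OCOC)c2 | intermediate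
21 | (1S,3S,7R,1′S,3′S,7′R)-tetra-O-MOM 3,3′-dichloro-[7.7]paracyclophane-1,1′-diyl bis(2,2-dimethylpropanoate) | CCCC[C@@H]1CCC[C@H](Cl)C[C@H](OC(=O)C(C)(C)C)c2cc(OCOC)c(c(OCOC)c2)[C@H](CCCC)CCC[C@H](Cl)C[C@H](OC(=O)C(C)(C)C)c2cc(OCOC)c1c(OCOC)c2 | intermediate
22 | (1S,3S,7R,1′S,3′S,7′R)-tetra-O-MOM 3,3′-dichloro-[7.7]paracyclophane-1,1′-diol | CCCC[C@@H]1CCC[C@H](Cl)C[C@H](O)c2cc(OCOC)c(c(OCOC)c2)[C@H](CCCC)CCC[C@H](Cl)C[C@H](O)c2cc(OCOC)c1c(OCOC)c2 | intermediate
23 | (1S,3S,7R,1′S,3′S,7′R)-tetra-O-MOM 3,3′-dichloro-1-methoxy-[7.7]paracyclophan-1′-ol | CCCC[C@@H]1CCC[C@H](Cl)C[C@H](OC)c2cc(OCOC)c(c(OCOC)c2)[C@H](CCCC)CCC[C@H](Cl)C[C@H](O)c2cc(OCOC)c1c(OCOC)c2 | intermediate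
24 | target | CCCC[C@@H]1CCC[C@H](Cl)C[C@H](OC)c2cc(O)c(c(O)c2)[C@H](CCCC)CCC[C@H](Cl)C[C@H](O)c2cc(O)c1c(O)c2 | target

**Step count and risks**

Total step count: 12. Longest linear sequence: 12 steps from 1 (both halves of the macrocycle come from the same monomer 16).

The three steps most likely to fail:

Step 8 (the proposed cascade). It may stall at the enone, give aldehyde self-Tishchenko products only, or open the ring by retro-aldol. The fallback uses known chemistry, sets out from 18 and comes back at 20. Nucleophilic asymmetric epoxidation of both enones [La(Oi-Pr)3/(R)-BINOL/Ph3As=O 1:1:1, 20 mol % per enone, TBHP, 4 Å MS, THF, rt] gives the bis-epoxy ketone (1R,2S,7R,1′R,2′S,7′R)-tetra-O-MOM 1,2:1′,2′-diepoxy-[7.7]paracyclophane-3,3′-dione F6, the benzylic C–O bonds being set by the catalyst. SmI2 (2.2 equiv per epoxide, THF/MeOH, −90 °C) cleaves the Cα–O bonds to the bis-β-hydroxy ketone (1S,7R,1′S,7′R)-tetra-O-MOM 1,1′-dihydroxy-[7.7]paracyclophane-3,3′-dione F7. A standard Evans–Tishchenko reduction [SmI2 30 mol %, t-BuCHO excess, THF, −10 °C] then gives 20.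

Step 4 (asymmetric allylic alkylation next to a di-ortho-substituted arene). Branched/linear ratio or ee may be poor. The fallback sets out from 3 and comes back at 12. Compound 3 is lithiated as in step 3 to 5, transmetalated (MgBr2·OEt2, then CuBr·SMe2, THF/Me2S, −40 °C) and added to (4S)-3-[(E)-hept-2-enoyl]-4-phenyl-1,3-oxazolidin-2-one F1, itself made in one step from commercial (E)-hept-2-enoic acid (PivCl, Et3N; lithiated (S)-4-phenyloxazolidin-2-one). Auxiliary-controlled conjugate addition anti to the 4-phenyl group of the chelated s-cis imide gives (4S)-3-{(3R)-3-[4-(dimethoxymethyl)-2,6-bis(methoxymethoxy)phenyl]heptanoyl}-4-phenyl-1,3-oxazolidin-2-one F2. LiBH4/MeOH (Et2O, 0 °C) cleaves the imide to (3R)-3-[4-(dimethoxymethyl)-2,6-bis(methoxymethoxy)phenyl]heptan-1-ol F3 with recovery of the auxiliary, and PPh3/I2/imidazole (CH2Cl2, 0 °C) gives 12.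

Step 7 (macrodimerisation). Oligomers may dominate. The fallback sets out from 16 and comes back at 18 by olefin metathesis instead of olefination. Compound 16 is added at −78 °C to Ph3P=CH2 (2.5 equiv, from Ph3PCH3Br/KHMDS, THF); one equivalent parks the ketophosphonate as its unreactive enolate and the rest methylenates the aldehyde, giving dimethyl {(6R)-6-[4-ethenyl-2,6-bis(methoxymethoxy)phenyl]-2-oxodecyl}phosphonate F4. Horner–Wadsworth–Emmons reaction with aqueous formaldehyde (K2CO3, THF/H2O, rt) gives the vinyl ketone (7R)-7-[4-ethenyl-2,6-bis(methoxymethoxy)phenyl]undec-1-en-3-one F5. Hoveyda–Grubbs II catalyst (10 mol %, toluene, 60 °C, 5 mM, argon sparge) then joins two molecules head-to-tail by styrene/enone cross-metathesis followed by ring-closing metathesis, giving 18.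

**Further compounds**

F1 | step 4 | (4S)-3-[(E)-hept-2-enoyl]-4-phenyl-1,3-oxazolidin-2-one | CCCC/C=C/C(=O)N1[C@@H](c2ccccc2)COC1=O
F2 | step 4 | (4S)-3-{(3R)-3-[4-(dimethoxymethyl)-2,6-bis(methoxymethoxy)phenyl]heptanoyl}-4-phenyl-1,3-oxazolidin-2-one | CCCC[C@H](CC(=O)N1[C@@H](c2ccccc2)COC1=O)c1c(OCOC)cc(C(OC)OC)cc1OCOC
F3 | step 4 | (3R)-3-[4-(dimethoxymethyl)-2,6-bis(methoxymethoxy)phenyl]heptan-1-ol | OCC[C@@H](CCCC)c1c(OCOC)cc(C(OC)OC)cc1OCOC
F4 | step 7 | dimethyl {(6R)-6-[4-ethenyl-2,6-bis(methoxymethoxy)phenyl]-2-oxodecyl}phosphonate | COP(=O)(OC)CC(=O)CCC[C@@H](CCCC)c1c(OCOC)cc(C=C)cc1OCOC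
F5 | step 7 | (7R)-7-[4-ethenyl-2,6-bis(methoxymethoxy)phenyl]undec-1-en-3-one | C=CC(=O)CCC[C@@H](CCCC)c1c(OCOC)cc(C=C)cc1OCOC
F6 | step 8 | (1R,2S,7R,1′R,2′S,7′R)-tetra-O-MOM 1,2:1′,2′-diepoxy-[7.7]paracyclophane-3,3′-dione | CCCC[C@@H]1CCCC(=O)[C@H]3O[C@@H]3c2cc(OCOC)c(c(OCOC)c2)[C@H](CCCC)CCCC(=O)[C@H]3O[C@@H]3c2cc(OCOC)c1c(OCOC)c2
F7 | step 8 | (1S,7R,1′S,7′R)-tetra-O-MOM 1,1′-dihydroxy-[7.7]paracyclophane-3,3′-dione | CCCC[C@@H]1CCCC(=O)C[C@H](O)c2cc(OCOC)c(c(OCOC)c2)[C@H](CCCC)CCCC(=O)C[C@H](O)c2cc(OCOC)c1c(OCOC)c2
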